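**Retrosynthetic overview**

- Labels: ring A carries C1–OMe, C2–H, C3–OH, C4–aroyl, C5–OH and C6–CH2; ring B carries C1–C=O, C2–Me, C4–OH and C6–OH. The primed rings are the other half, whose ring B' has C6–OMe.
- Feature used: without its C4 oxygen, C4–H of ring B and of ring B' is the only aryl C–H with hydrogen on both neighbours, whereas C2–H of rings A and A' sits between two oxygen-bearing carbons. The last two C–O bonds are therefore made by steric C–H borylation–oxidation of 18 to 20, and acid then removes five MOM ethers.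
- Precursor 18 is cut at both aryl–CH2 bonds: ring A bromides 10 and 15 are joined through bis[(pinacolato)boryl]methane 16 by two Suzuki–Miyaura couplings.
- Both bromides come from one ring A aldehyde 4, made by a single lithiation of bis(MOM) ether 2 between its OMOM groups and formylation. The ring B aryllithium from bromoarene 6 or 11 adds to 4, and oxidation to the benzophenone and bromination at the free ring A position follow.
- No ring is formed; rings A, B, A' and B' are all purchased arenes.

Key step: step 12

Remarks on the chemistry: the target is achiral; carbinols 8 and 13 are racemic and lose their stereocentre on oxidation. Compound 16 is taken as a purchased one-carbon building block. The ring B and ring B' units are bought as 2-bromo-3-methylphenol 5 and 2-bromo-3-methylanisole 11, so that each aryl–carbonyl bond is made by adding a ring B aryllithium to the common ring A aldehyde 4.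

**Step 1**
Reactants: 1 5-methoxyresorcinol
Product: 2 1-methoxy-3,5-bis(methoxymethoxy)benzene
Conditions: NaH, MOMCl, DMF, 0 °C → rt
Reagents that add atoms: chloromethyl methyl ether (MOMCl), COCCl
Why: Williamson-type O-alkylation of both sodium phenoxides by the reactive α-chloro ether installs the MOM groups, which serve as protecting groups and as directing groups for step 2.

**Step 2**
Reactants: 2 1-methoxy-3,5-bis(methoxymethoxy)benzene
Product: 4 4-methoxy-2,6-bis(methoxymethoxy)benzaldehyde, via aryllithium 3 (not isolated)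
Conditions: n-BuLi, THF, 0 °C → rt; then DMF, −78 °C → rt; H2O
Reagents that add atoms: N,N-dimethylformamide (DMF), CN(C)C=O
Why: Directed ortho-metalation removes the C–H flanked by the two chelating OMOM groups (OMOM outranks OMe as a director), and formylation of the aryllithium by DMF stops at the hemiaminal alkoxide, which releases the aldehyde only on aqueous work-up.

**Step 3**
Reactants: 5 2-bromo-3-methylphenol
Product: 6 2-bromo-1-(methoxymethoxy)-3-methylbenzene
Conditions: NaH, MOMCl, DMF, 0 °C → rt
Reagents that add atoms: chloromethyl methyl ether (MOMCl), COCCl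
Why: The same phenoxide O-alkylation protects the ring B hydroxyl as its MOM ether; the aryl bromide is inert to these conditions.

**Step 4**
Reactants: 6 2-bromo-1-(methoxymethoxy)-3-methylbenzene; 4 4-methoxy-2,6-bis(methoxymethoxy)benzaldehyde
Product: 8 rac-[4-methoxy-2,6-bis(methoxymethoxy)phenyl][2-(methoxymethoxy)-6-methylphenyl]methanol, via aryllithium 7 (not isolated)
Conditions: n-BuLi (1.05 equiv), THF, −78 °C; then 4, −78 → 0 °C; H2O
Reagents that add atoms: none
Why: Bromine–lithium exchange at −78 °C is far faster than ortho-metalation or benzylic deprotonation and gives the ring B aryllithium, which adds 1,2 to the non-enolisable aldehyde; the carbinol centre forms as a racemate and is removed in step 5.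

**Step 5**
Reactants: 8 rac-[4-methoxy-2,6-bis(methoxymethoxy)phenyl][2-(methoxymethoxy)-6-methylphenyl]methanol
Product: 9 [4-methoxy-2,6-bis(methoxymethoxy)phenyl][2-(methoxymethoxy)-6-methylphenyl]methanone
Conditions: DMP, pyridine, CH2Cl2, 0 °C → rt
Reagents that add atoms: none
Why: Dess–Martin oxidation converts even tetra-ortho-substituted benzhydrols to benzophenones, and the pyridine buffer protects the MOM ethers and the ionisable benzhydrol from acetic acid.

**Step 6**
Reactants: 9 [4-methoxy-2,6-bis(methoxymethoxy)phenyl][2-(methoxymethoxy)-6-methylphenyl]methanone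
Product: 10 [3-bromo-4-methoxy-2,6-bis(methoxymethoxy)phenyl][2-(methoxymethoxy)-6-methylphenyl]methanone
Conditions: NBS (1.0 equiv), MeCN, 0 °C, dark
Reagents that add atoms: N-bromosuccinimide, O=C1CCC(=O)N1Br
Why: Electrophilic aromatic bromination should go to ring A, whose free position is ortho/para to three oxygens, and not to ring B with one oxygen donor; the two free ring A positions are equivalent, so one monobromide is expected.

**Step 7**
Reactants: 11 2-bromo-1-methoxy-3-methylbenzene (2-bromo-3-methylanisole); 4 4-methoxy-2,6-bis(methoxymethoxy)benzaldehyde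
Product: 13 rac-[4-methoxy-2,6-bis(methoxymethoxy)phenyl](2-methoxy-6-methylphenyl)methanol, via aryllithium 12 (not isolated)
Conditions: n-BuLi (1.05 equiv), THF, −78 °C; then 4, −78 → 0 °C; H2O
Reagents that add atoms: none
Why: The same bromine–lithium exchange and carbonyl addition as in step 4, now with the methyl ether bromoarene; the racemic carbinol centre is removed in step 8.

**Step 8**
Reactants: 13 rac-[4-methoxy-2,6-bis(methoxymethoxy)phenyl](2-methoxy-6-methylphenyl)methanol
Product: 14 [4-methoxy-2,6-bis(methoxymethoxy)phenyl](2-methoxy-6-methylphenyl)methanone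
Conditions: DMP, pyridine, CH2Cl2, 0 °C → rt
Reagents that add atoms: none
Why: Buffered Dess–Martin oxidation of the hindered benzhydrol gives the benzophenone without loss of the acid-labile MOM ethers.

**Step 9**
Reactants: 14 [4-methoxy-2,6-bis(methoxymethoxy)phenyl](2-methoxy-6-methylphenyl)methanone
Product: 15 [3-bromo-4-methoxy-2,6-bis(methoxymethoxy)phenyl](2-methoxy-6-methylphenyl)methanone
Conditions: NBS (1.0 equiv), MeCN, 0 °C, dark
Reagents that add atoms: N-bromosuccinimide, O=C1CCC(=O)N1Br
Why: As in step 6, electrophilic bromination should select the trioxygenated ring A' over the mono-oxygenated ring B', and both free ring A' positions lead to the same product.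

**Step 10**
Reactants: 10 [3-bromo-4-methoxy-2,6-bis(methoxymethoxy)phenyl][2-(methoxymethoxy)-6-methylphenyl]methanone; 16 bis[(pinacolato)boryl]methane
Product: 17 {4-methoxy-2,6-bis(methoxymethoxy)-3-[(4,4,5,5-tetramethyl-1,3,2-dioxaborolan-2-yl)methyl]phenyl}[2-(methoxymethoxy)-6-methylphenyl]methanone
Conditions: 16 (1.5 equiv), Pd[P(t-Bu)3]2 (cat.), aq KOH, 1,4-dioxane, rt
Reagents that add atoms: none
Why: Chemoselective Suzuki–Miyaura coupling of a gem-diborylmethane: the hydroxide borate transmetalates fast because of the neighbouring boryl group, so one C–B bond should react at room temperature, and the zerovalent palladium complex Pd[P(t-Bu)3]2 inserts into hindered, electron-rich aryl bromides.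

**Step 11**
Reactants: 17 benzylic boronate from step 10; 15 [3-bromo-4-methoxy-2,6-bis(methoxymethoxy)phenyl](2-methoxy-6-methylphenyl)methanone
Product: 18 4,4'-dideoxy pentakis(methoxymethyl) bis-benzophenone: {3-[[3-(2-(methoxymethoxy)-6-methylbenzoyl)-6-methoxy-2,4-bis(methoxymethoxy)phenyl]methyl]-4-methoxy-2,6-bis(methoxymethoxy)phenyl}(2-methoxy-6-methylphenyl)methanone
Conditions: Pd(OAc)2 (cat.), SPhos, K3PO4, toluene/H2O, 90 °C
Reagents that add atoms: none
Why: sp3–sp2 Suzuki–Miyaura coupling of a primary benzylic boronate (no β-hydrogen) with an aryl bromide; Pd(OAc)2 (divalent palladium) is reduced in the flask to a zerovalent SPhos complex, a ligand suited to di-ortho-substituted electron-rich aryl halides.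

**Step 12**
Reactants: 18 4,4'-dideoxy pentakis(methoxymethyl) bis-benzophenone
Product: 20 pentakis(methoxymethyl) ether of the target with free C4–OH on ring B and ring B', via bis(pinacolboronate) 19 (not isolated)
Conditions: [Ir(OMe)(cod)]2 (cat.), 4,4'-di-tert-butyl-2,2'-bipyridine (dtbpy), B2pin2 (excess), THF, 80 °C (sealed vessel); then NaBO3·4H2O, THF/H2O, rt
Reagents that add atoms: bis(pinacolato)diboron, CC1(C)OB(OC1(C)C)B1OC(C)(C)C(C)(C)O1; sodium perborate, [Na+].[Na+].O[B-]1(O)OO[B-](O)(O)OO1
Why: [Ir(OMe)(cod)]2 (monovalent iridium), dtbpy and B2pin2 form the 16-electron tris-boryl trivalent iridium complex (dtbpy)Ir(Bpin)3, which cleaves an aryl C–H bond and releases the aryl boronate by C–B reductive elimination; perborate then adds to boron and the aryl group migrates from boron to oxygen, so each C–B bond becomes a C–O bond at the same carbon. The closest known reaction type is the sterically governed iridium-catalysed C–H borylation of 1,2,3-trisubstituted benzenes at C5 with one-pot oxidation to the phenol. The step closes no ring and creates no stereocentre; it forms the C4–O bonds of ring B and ring B'. Site selectivity is the only selectivity needed and is steric: the catalyst has one open coordination site and avoids any C–H next to a substituent, so C3–H (beside the methyl), C5–H (beside OMOM or OMe) and C2–H of rings A and A' (between OMe and OMOM) should be left, while C4–H of each B ring has hydrogen on both sides. Ketone-directed borylation cannot interfere because all four positions ortho to each carbonyl are substituted, and MOM ethers are used because they carry no aryl C–H of their own. The two B rings are remote and react independently, so excess B2pin2 should drive both to the boronate before the oxidant is added.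

**Step 13**
Reactants: 20 pentakis(methoxymethyl) ether of the target with free C4–OH on ring B and ring B'
Product: 21 {3-[[2,4-dihydroxy-3-(2,4-dihydroxy-6-methylbenzoyl)-6-methoxyphenyl]methyl]-2,6-dihydroxy-4-methoxyphenyl}(4-hydroxy-2-methoxy-6-methylphenyl)methanone (CNP0596095.0)
Conditions: 3 M aq HCl, MeOH, 40 °C
Reagents that add atoms: none
Why: Acid-catalysed acetal cleavage (transacetalisation to dimethoxymethane) removes all five MOM ethers, while the aryl methyl ethers, the diaryl ketones and the diarylmethane should be stable to dilute HCl in methanol.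

**Compound list**

1 | 5-methoxyresorcinol | COc1cc(O)cc(O)c1 | starting material
2 | 1-methoxy-3,5-bis(methoxymethoxy)benzene | COc1cc(OCOC)cc(OCOC)c1 | intermediate
3 | [4-methoxy-2,6-bis(methoxymethoxy)phenyl]lithium | [Li]c1c(OCOC)cc(OC)cc1OCOC | intermediate (not isolated)
4 | 4-methoxy-2,6-bis(methoxymethoxy)benzaldehyde | COc1cc(OCOC)c(C=O)c(OCOC)c1 | intermediate
5 | 2-bromo-3-methylphenol | Cc1cccc(O)c1Br | starting material
6 | 2-bromo-1-(methoxymethoxy)-3-methylbenzene | COCOc1cccc(C)c1Br | intermediate
7 | [2-(methoxymethoxy)-6-methylphenyl]lithium | [Li]c1c(C)cccc1OCOC | intermediate (not isolated)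
8 | rac-[4-methoxy-2,6-bis(methoxymethoxy)phenyl][2-(methoxymethoxy)-6-methylphenyl]methanol | COc1cc(OCOC)c(C(O)c2c(C)cccc2OCOC)c(OCOC)c1 | intermediate
9 | [4-methoxy-2,6-bis(methoxymethoxy)phenyl][2-(methoxymethoxy)-6-methylphenyl]methanone | COc1cc(OCOC)c(C(=O)c2c(C)cccc2OCOC)c(OCOC)c1 | intermediate
10 | [3-bromo-4-methoxy-2,6-bis(methoxymethoxy)phenyl][2-(methoxymethoxy)-6-methylphenyl]methanone | COc1cc(OCOC)c(C(=O)c2c(C)cccc2OCOC)c(OCOC)c1Br | intermediate
11 | 2-bromo-1-methoxy-3-methylbenzene (2-bromo-3-methylanisole) | COc1cccc(C)c1Br | starting material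
12 | (2-methoxy-6-methylphenyl)lithium | [Li]c1c(C)cccc1OC | intermediate (not isolated)
13 | rac-[4-methoxy-2,6-bis(methoxymethoxy)phenyl](2-methoxy-6-methylphenyl)methanol | COc1cc(OCOC)c(C(O)c2c(C)cccc2OC)c(OCOC)c1 | intermediate
14 | [4-methoxy-2,6-bis(methoxymethoxy)phenyl](2-methoxy-6-methylphenyl)methanone | COc1cc(OCOC)c(C(=O)c2c(C)cccc2OC)c(OCOC)c1 | intermediate
15 | [3-bromo-4-methoxy-2,6-bis(methoxymethoxy)phenyl](2-methoxy-6-methylphenyl)methanone | COc1cc(OCOC)c(C(=O)c2c(C)cccc2OC)c(OCOC)c1Br | intermediate
16 | bis[(pinacolato)boryl]methane | CC1(C)OB(CB2OC(C)(C)C(C)(C)O2)OC1(C)C | starting material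
17 | {4-methoxy-2,6-bis(methoxymethoxy)-3-[(4,4,5,5-tetramethyl-1,3,2-dioxaborolan-2-yl)methyl]phenyl}[2-(methoxymethoxy)-6-methylphenyl]methanone | COc1cc(OCOC)c(C(=O)c2c(C)cccc2OCOC)c(OCOC)c1CB1OC(C)(C)C(C)(C)O1 | intermediate
18 | 4,4'-dideoxy pentakis(methoxymethyl) bis-benzophenone (C4–H on rings B and B') | COc1cc(OCOC)c(C(=O)c2c(C)cccc2OCOC)c(OCOC)c1Cc1c(OC)cc(OCOC)c(C(=O)c2c(C)cccc2OC)c1OCOC | intermediate
19 | bis(C4-pinacolboronate) of 18 on rings B and B' | COc1cc(OCOC)c(C(=O)c2c(C)cc(B3OC(C)(C)C(C)(C)O3)cc2OCOC)c(OCOC)c1Cc1c(OC)cc(OCOC)c(C(=O)c2c(C)cc(B3OC(C)(C)C(C)(C)O3)cc2OC)c1OCOC | intermediate (not isolated)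
20 | pentakis(methoxymethyl) ether of the target with free C4–OH on rings B and B' | COc1cc(OCOC)c(C(=O)c2c(C)cc(O)cc2OCOC)c(OCOC)c1Cc1c(OC)cc(OCOC)c(C(=O)c2c(C)cc(O)cc2OC)c1OCOC | intermediate
21 | {3-[[2,4-dihydroxy-3-(2,4-dihydroxy-6-methylbenzoyl)-6-methoxyphenyl]methyl]-2,6-dihydroxy-4-methoxyphenyl}(4-hydroxy-2-methoxy-6-methylphenyl)methanone (CNP0596095.0) | COc1cc(O)c(C(=O)c2c(C)cc(O)cc2O)c(O)c1Cc1c(OC)cc(O)c(C(=O)c2c(C)cc(O)cc2OC)c1O | target

**Step count**

Total: 13 steps. Longest linear sequence: 9 steps (steps 1, 2, 4, 5, 6, 10, 11, 12, 13).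

**Steps most likely to fail**

Step 12. The second borylation may stall through catalyst inhibition by the many Lewis-basic oxygens, site control may erode next to the small OMe of ring B', or the perborate stage may cleave the new para-hydroxy ketone in a Dakin-type oxidation. The fallback abandons the C–H oxidation and brings the C4 oxygen in with the ring B building blocks; it sets out from 2 and comes back at 21. Purchased 2,4-dihydroxy-6-methylbenzaldehyde is protected twice (NaH, MOMCl, DMF) to 2,4-bis(methoxymethoxy)-6-methylbenzaldehyde F1. Aryllithium 3, generated from 2 with n-BuLi, adds to it to give the ring B oxygenated carbinol F2, DMP gives the ring B oxygenated ketone F3, and NBS gives the ring A bromide F4; ring A, with three oxygen donors, should remain the more nucleophilic ring, although this selectivity is narrower than in step 6. For the other half the same purchased aldehyde is alkylated only at its non-chelated 4-hydroxyl (MOMCl, K2CO3, acetone) to 2-hydroxy-4-(methoxymethoxy)-6-methylbenzaldehyde F5, and MeI with K2CO3 gives 2-methoxy-4-(methoxymethoxy)-6-methylbenzaldehyde F6. Addition of aryllithium 3 then gives the ring B' oxygenated carbinol F7, DMP gives the ring B' oxygenated ketone F8 and NBS gives the ring A' bromide F9. F4 and 16 give the oxygenated benzylic boronate F10, which couples with F9 to the heptakis(methoxymethyl) ether of the target F11. Aqueous HCl in methanol then gives 21.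

Step 11. Protodeboronation of the benzylic boronate may outrun transmetalation to the crowded aryl-palladium species. The fallback reverses the polarity of the union; it sets out from 17 and 15 and comes back at 18. NaBO3·4H2O oxidises 17 to the ring A benzylic alcohol F12, and ClCO2Me with pyridine gives the benzylic methyl carbonate F13. Miyaura borylation of 15 (PdCl2(dppf), B2pin2, KOAc, dioxane, 90 °C) gives the ring A' aryl pinacolboronate F14. Coupling of F13 with F14 ([Pd(η3-C3H5)Cl]2, 1,5-bis(diphenylphosphino)pentane, K2CO3, aq DMF, 80 °C) through an η3-benzyl divalent palladium intermediate gives 18.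

Step 10. Oxidative addition into the doubly flanked, electron-rich C–Br bond may be slow at room temperature, and heating may cause a second arylation of the gem-diboryl reagent. The fallback installs the boron and the carbon separately; it sets out from 10 and comes back at 17. Miyaura borylation of 10 (PdCl2(dppf), B2pin2, KOAc, dioxane, 90 °C) gives the ring A aryl pinacolboronate F15. Matteson one-carbon homologation (BrCH2Cl, n-BuLi, THF, −78 °C → rt; chloromethyllithium generated in the presence of the boronate) then gives 17. The tetra-ortho-substituted ketone should be too hindered to compete for the organolithium.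

**Further compounds**

F1 | step 12 | 2,4-bis(methoxymethoxy)-6-methylbenzaldehyde | O=Cc1c(C)cc(OCOC)cc1OCOC
F2 | step 12 | rac-[4-methoxy-2,6-bis(methoxymethoxy)phenyl][2,4-bis(methoxymethoxy)-6-methylphenyl]methanol | COc1cc(OCOC)c(C(O)c2c(C)cc(OCOC)cc2OCOC)c(OCOC)c1
F3 | step 12 | [4-methoxy-2,6-bis(methoxymethoxy)phenyl][2,4-bis(methoxymethoxy)-6-methylphenyl]methanone | COc1cc(OCOC)c(C(=O)c2c(C)cc(OCOC)cc2OCOC)c(OCOC)c1
F4 | step 12 | [3-bromo-4-methoxy-2,6-bis(methoxymethoxy)phenyl][2,4-bis(methoxymethoxy)-6-methylphenyl]methanone | COc1cc(OCOC)c(C(=O)c2c(C)cc(OCOC)cc2OCOC)c(OCOC)c1Br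
F5 | step 12 | 2-hydroxy-4-(methoxymethoxy)-6-methylbenzaldehyde | O=Cc1c(C)cc(OCOC)cc1O
F6 | step 12 | 2-methoxy-4-(methoxymethoxy)-6-methylbenzaldehyde | O=Cc1c(C)cc(OCOC)cc1OC
F7 | step 12 | rac-[4-methoxy-2,6-bis(methoxymethoxy)phenyl][2-methoxy-4-(methoxymethoxy)-6-methylphenyl]methanol | COc1cc(OCOC)c(C(O)c2c(C)cc(OCOC)cc2OC)c(OCOC)c1
F8 | step 12 | [4-methoxy-2,6-bis(methoxymethoxy)phenyl][2-methoxy-4-(methoxymethoxy)-6-methylphenyl]methanone | COc1cc(OCOC)c(C(=O)c2c(C)cc(OCOC)cc2OC)c(OCOC)c1
F9 | step 12 | [3-bromo-4-methoxy-2,6-bis(methoxymethoxy)phenyl][2-methoxy-4-(methoxymethoxy)-6-methylphenyl]methanone | COc1cc(OCOC)c(C(=O)c2c(C)cc(OCOC)cc2OC)c(OCOC)c1Br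
F10 | step 12 | {4-methoxy-2,6-bis(methoxymethoxy)-3-[(4,4,5,5-tetramethyl-1,3,2-dioxaborolan-2-yl)methyl]phenyl}[2,4-bis(methoxymethoxy)-6-methylphenyl]methanone | COc1cc(OCOC)c(C(=O)c2c(C)cc(OCOC)cc2OCOC)c(OCOC)c1CB1OC(C)(C)C(C)(C)O1
F11 | step 12 | heptakis(methoxymethyl) ether of the target | COc1cc(OCOC)c(C(=O)c2c(C)cc(OCOC)cc2OCOC)c(OCOC)c1Cc1c(OC)cc(OCOC)c(C(=O)c2c(C)cc(OCOC)cc2OC)c1OCOC
F12 | step 11 | [3-(hydroxymethyl)-4-methoxy-2,6-bis(methoxymethoxy)phenyl][2-(methoxymethoxy)-6-methylphenyl]methanone | COc1cc(OCOC)c(C(=O)c2c(C)cccc2OCOC)c(OCOC)c1CO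
F13 | step 11 | {6-methoxy-2,4-bis(methoxymethoxy)-3-[2-(methoxymethoxy)-6-methylbenzoyl]phenyl}methyl methyl carbonate | COc1cc(OCOC)c(C(=O)c2c(C)cccc2OCOC)c(OCOC)c1COC(=O)OC
F14 | step 11 | [4-methoxy-2,6-bis(methoxymethoxy)-3-(4,4,5,5-tetramethyl-1,3,2-dioxaborolan-2-yl)phenyl](2-methoxy-6-methylphenyl)methanone | COc1cc(OCOC)c(C(=O)c2c(C)cccc2OC)c(OCOC)c1B1OC(C)(C)C(C)(C)O1
F15 | step 10 | [4-methoxy-2,6-bis(methoxymethoxy)-3-(4,4,5,5-tetramethyl-1,3,2-dioxaborolan-2-yl)phenyl][2-(methoxymethoxy)-6-methylphenyl]methanone | COc1cc(OCOC)c(C(=O)c2c(C)cccc2OCOC)c(OCOC)c1B1OC(C)(C)C(C)(C)O1
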